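**Target as read from the SMILES:** (2R,3R,4R)-2-(4-hydroxy-3-methoxyphenyl)-3-methyl-4-(4-hydroxy-3,5-dimethoxybenzyl)oxolane. The ring is all-trans: 2-aryl/3-methyl trans, 3-methyl/4-benzyl trans, so 2-aryl and 4-benzyl are cis.

**Assumption:** O-benzylvanillin, (E)-crotylboronic acid pinacol ester, 4-bromo-2,6-dimethoxyphenol and (R)-TRIP are taken as commercial. The sense of induction in Step 1 is assigned from recalled precedent, so the configuration of 3 should be confirmed (Mosher ester) before proceeding.

## Retrosynthetic overview

1. Target ⇐ its bis(benzyl) ether, by global hydrogenolysis at the end.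
2. The oxolane is the only ring formed and is made last. The C4–C5 bond, the C4 stereocentre and the CH2–aryl bond are disconnected together to an acyclic O-(carboxymethyl) homoallylic ether plus a syringyl bromide (new decarboxylative alkoxymethyl-radical 5-exo cyclisation / Ni arylation cascade).
3. Alkoxyacetic acid ⇐ anti homoallylic alcohol + bromoacetic acid (Williamson).
4. Anti homoallylic alcohol (C2 and C3 stereocentres) ⇐ O-benzylvanillin + (E)-crotylboronate (catalytic asymmetric crotylboration).
5. Syringyl bromide ⇐ 4-bromo-2,6-dimethoxyphenol + benzyl bromide.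

## Route

**Step 1**
Reactants: 1, 4-(benzyloxy)-3-methoxybenzaldehyde; 2, (E)-crotylboronic acid pinacol ester
Product: 3, (1R,2R)-1-[4-(benzyloxy)-3-methoxyphenyl]-2-methylbut-3-en-1-ol (anti)
Conditions: (R)-TRIP (5 mol%), 2 (1.3 equiv), 4 Å MS, PhMe, −30 → 0 °C; aqueous work-up
Reagents that add atoms: (E)-crotyl-Bpin (compound 2), C/C=C/CB1OC(C)(C)C(C)(C)O1 (only the C4H7 crotyl unit is retained)
Why: Chiral phosphoric acid-catalysed crotylboration through a closed Zimmerman–Traxler chair, in which the (E)-crotyl geometry gives the anti relationship and (R)-TRIP directs Re-face attack on the aldehyde; this sets the future C2 (R) and C3 (R).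

**Step 2**
Reactants: 3; 4, bromoacetic acid
Product: 5, 2-{[(1R,2R)-1-[4-(benzyloxy)-3-methoxyphenyl]-2-methylbut-3-en-1-yl]oxy}acetic acid
Conditions: NaH (3 equiv), THF, 0 °C; BrCH2CO2H (1.5 equiv), cat. Bu4NI, 0 → 50 °C; H3O+ work-up (pH 3, cold)
Reagents that add atoms: bromoacetic acid (compound 4), OC(=O)CBr
Why: Williamson etherification of the sodium alkoxide with sodium bromoacetate; no bond to either stereocentre is broken, and the benzyl ether and terminal alkene are inert to NaH.

**Step 3**
Reactants: 6, 4-bromo-2,6-dimethoxyphenol; 7, benzyl bromide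
Product: 8, 2-(benzyloxy)-5-bromo-1,3-dimethoxybenzene
Conditions: BnBr (1.2 equiv), K2CO3, DMF, 60 °C
Reagents that add atoms: benzyl bromide (compound 7), BrCc1ccccc1
Why: Standard Williamson O-benzylation of a phenol; the aryl bromide is untouched.

**Step 4 (key step, proposed new transformation)**
Reactants: 5; 8 (1.5 equiv)
Product: 9, (2R,3R,4R)-2-[4-(benzyloxy)-3-methoxyphenyl]-4-{[4-(benzyloxy)-3,5-dimethoxyphenyl]methyl}-3-methyloxolane
Conditions: Ir[dF(CF3)ppy]2(dtbbpy)PF6 (1 mol%), NiCl2·glyme (5 mol%), dtbbpy (6 mol%), Cs2CO3 (1.5 equiv), degassed DMSO (0.05 M, about 2.5 mM Ni), 450 nm LEDs, 25 °C; chromatography to remove minor diastereomers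
Reagents that add atoms: none (both fragments are numbered reactants; CO2 and HBr are lost)
Why: Proposed new method: a decarboxylative alkoxymethyl-radical 5-exo cyclisation / Ni aryl cross-coupling cascade, in which photo-oxidation of the caesium carboxylate and loss of CO2 give ArCH(R)–O–CH2•, which cyclises onto the vinyl group (expected to outpace bimolecular capture by millimolar Ni) through a Beckwith–Houk chair with aryl and methyl pseudo-equatorial, giving the 2,4-cis/3,4-trans (all-trans) oxolan-4-ylmethyl radical and hence C4 (R); that primary radical is captured by (dtbbpy)Ni(Ar)Br from 8 and reductive elimination forms the CH2–aryl bond. The closest known reaction types are metallaphotoredox decarboxylative arylation of α-oxy acids, Ni-mediated radical cyclisation/aryl coupling of halo-alkenes, and tin-hydride cyclisation of alkoxymethyl radicals to 2,4-cis/3,4-trans oxolanes.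

**Step 5**
Reactants: 9
Product: 10, 4-{[(3R,4R,5R)-5-(4-hydroxy-3-methoxyphenyl)-4-methyloxolan-3-yl]methyl}-2,6-dimethoxyphenol (target)
Conditions: H2 (1 atm), 10% Pd/C, EtOAc, rt; stop at full conversion
Reagents that add atoms: none
Why: Hydrogenolysis of the two aryl benzyl ethers, which is expected to be faster than cleavage of the ring benzylic C2–O bond under neutral conditions; no stereocentre is involved.

## Compound list

1 | 4-(benzyloxy)-3-methoxybenzaldehyde | COc1cc(C=O)ccc1OCc1ccccc1 | starting material
2 | (E)-crotylboronic acid pinacol ester | C/C=C/CB1OC(C)(C)C(C)(C)O1 | starting material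
3 | (1R,2R)-1-[4-(benzyloxy)-3-methoxyphenyl]-2-methylbut-3-en-1-ol | COc1cc([C@H](O)[C@H](C)C=C)ccc1OCc1ccccc1 | intermediate
4 | bromoacetic acid | OC(=O)CBr | starting material
5 | 2-{[(1R,2R)-1-[4-(benzyloxy)-3-methoxyphenyl]-2-methylbut-3-en-1-yl]oxy}acetic acid | COc1cc([C@H](OCC(=O)O)[C@H](C)C=C)ccc1OCc1ccccc1 | intermediate
6 | 4-bromo-2,6-dimethoxyphenol | COc1cc(Br)cc(OC)c1O | starting material
7 | benzyl bromide | BrCc1ccccc1 | starting material
8 | 2-(benzyloxy)-5-bromo-1,3-dimethoxybenzene | COc1cc(Br)cc(OC)c1OCc1ccccc1 | intermediate
9 | (2R,3R,4R)-2-[4-(benzyloxy)-3-methoxyphenyl]-4-{[4-(benzyloxy)-3,5-dimethoxyphenyl]methyl}-3-methyloxolane | COc1cc([C@@H]2OC[C@H](Cc3cc(OC)c(OCc4ccccc4)c(OC)c3)[C@H]2C)ccc1OCc1ccccc1 | intermediate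
10 | 4-{[(3R,4R,5R)-5-(4-hydroxy-3-methoxyphenyl)-4-methyloxolan-3-yl]methyl}-2,6-dimethoxyphenol | COc1cc([C@@H]2OC[C@H](Cc3cc(OC)c(O)c(OC)c3)[C@H]2C)ccc1O | target

## Summary

**Total step count:** 5
**Longest linear sequence:** 4 steps (1 → 3 → 5 → 9 → 10)

**Three steps most likely to fail**

1. **Step 4 (proposed new cascade).** Likely failure modes are Ni capture of the alkoxymethyl radical before cyclisation (acyclic benzyl ether), H-atom reduction of the cyclised radical (4-methyl oxolane), β-scission of the alkoxymethyl radical to formaldehyde and a benzylic radical, and modest diastereoselectivity.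
 Fallback (known chemistry): put the syringyl ring on the alkene first by cross-metathesis of 3 with 2-(benzyloxy)-1,3-dimethoxy-5-vinylbenzene (from 8 and potassium vinyltrifluoroborate, Suzuki). Convert the alcohol to its (phenylselanyl)methyl ether, then run a classical Bu3SnH/AIBN alkoxymethyl-radical 5-exo cyclisation onto the styrene (PhH, 80 °C). The benzylic radical is reduced by the tin hydride, giving 9 through the same chair transition state.

2. **Step 5 (debenzylation).** The risk is competing hydrogenolysis of the electron-rich benzylic C2–O bond, which would open the ring.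
 Fallback: change the protecting-group strategy. Carry both phenols as TIPS ethers from the start (TIPSCl/imidazole on vanillin and on 6) and unmask at the end with TBAF/AcOH, so no reductive step is needed.

3. **Step 2 (O-alkylation).** The hindered secondary benzylic alkoxide may react slowly, and bromoacetate can self-condense.
 Fallback: Rh2(OAc)4-catalysed O–H insertion of ethyl diazoacetate into 3 under neutral conditions, then LiOH saponification to 5.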